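**Strategy.** The 14-membered carbocycle is derived from a 16-membered allyl β-keto lactone in which the future C9–C10 bond is replaced by a C9–C(=O)–O–C10 ester bridge. The route exploits the position of that bond between C9, alpha to C8 (the carbon that carries the exocyclic methylene C19, held as a ketone), and C10, the allylic terminus of the E-configured C11=C12 alkene. Zerovalent palladium ionises the lactone, CO2 is expelled and the C9 enolate closes onto C10, contracting the ring by two atoms. The precursor is an easily closed macrolactone that already holds C1, C2 and C7, both trisubstituted alkenes and three silyl ethers.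

Key step: step 18

Remark: locants are cembrane numbers (C1–C20); the keto lactone 26 and the ketone 27 are used as (1R,2S,7R), E at C11=C12, with C2 and C5 cis across C3=C4, which is the arrangement of the target.
Remark: the CIP label at C2 is R in the alkyne, stannane and iodide intermediates and S once the C4–C5 bond exists; the spatial arrangement does not change.
Assumption: the sense of induction in step 6 is set by the choice of ligand enantiomer, and the enantiomer that gives the (2R) propargylic carbinol 10 is used; the anti C1/C2 relation is intrinsic to the reaction.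

**Route**

Step 1
Reactants: 1 geraniol
Product: 3 geranyl 4-methoxybenzyl ether, via sodium geranoxide 2 (not isolated)
Conditions: NaH, THF/DMF, 0 °C; then PMBCl, Bu4NI (cat.), 0 °C to rt
Reagents that add atoms: 4-methoxybenzyl chloride, COc1ccc(CCl)cc1
Why: Williamson etherification of the primary allylic alkoxide; the PMB ether should survive the chromium, ruthenium, zinc, palladium and enolate steps and can later be removed oxidatively without touching silyl ethers.

Step 2
Reactants: 3 geranyl 4-methoxybenzyl ether
Product: 4 (2E,6E)-8-[(4-methoxybenzyl)oxy]-2,6-dimethylocta-2,6-dien-1-ol (C16 alcohol)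
Conditions: SeO2 (cat.), t-BuOOH, salicylic acid (cat.), CH2Cl2, 0 °C to rt, stopped at partial conversion with recycling of 3
Reagents that add atoms: tert-butyl hydroperoxide, CC(C)(C)OO
Why: SeO2-catalysed allylic oxidation (ene reaction, then [2,3]-sigmatropic shift) should hydroxylate the E-methyl group of the electron-rich terminal alkene, while the C11=C12 alkene is deactivated by its allylic ether oxygen.

Step 3
Reactants: 4 C16 alcohol
Product: 5 (2E,6E)-8-bromo-1-[(4-methoxybenzyl)oxy]-3,7-dimethylocta-2,6-diene (C16 bromide)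
Conditions: CBr4, PPh3, CH2Cl2, 0 °C
Reagents that add atoms: carbon tetrabromide, BrC(Br)(Br)Br
Why: Appel bromination replaces the primary allylic hydroxyl by SN2 at low temperature, so the E alkene should not transpose.

Step 4
Reactants: 6 2-butyne-1,4-diol
Product: 7 4-hydroxybut-2-yn-1-yl acetate
Conditions: Ac2O (0.3 equiv), pyridine, DMAP (cat.), THF, 0 °C; excess diol removed by aqueous wash
Reagents that add atoms: acetic anhydride, CC(=O)OC(C)=O
Why: Statistical mono-acylation with the diol in excess should keep diacetate low, and the water-soluble diol is washed out.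

Step 5
Reactants: 7 4-hydroxybut-2-yn-1-yl acetate
Product: 8 4-oxobut-2-yn-1-yl acetate (C2–C4/C18 ynal)
Conditions: MnO2 (activated), CH2Cl2, rt
Reagents that add atoms: none
Why: MnO2 oxidises propargylic alcohols to ynals under neutral conditions that leave the acetate intact.

Step 6
Reactants: 5 C16 bromide; 8 ynal
Product: 10 (4R,5R,8E)-4-hydroxy-10-[(4-methoxybenzyl)oxy]-8-methyl-5-(prop-1-en-2-yl)dec-8-en-2-yn-1-yl acetate [cembrane (1R,2R), free OH at C2], via C2 trimethylsilyl ether 9 (not isolated)
Conditions: CrCl2 (10 mol%), chiral carbazole-1,8-bis(oxazoline) ligand (12 mol%), Mn powder, TMSCl, i-Pr2NEt (cat.), THF, rt; then 1 M HCl, THF, 0 °C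
Reagents that add atoms: none
Why: Nozaki–Hiyama–Kishi allylation: the allylchromium reagent from 5 adds through its γ-carbon (C1) in a closed chair-like transition state with the C14 chain equatorial, which should set the anti C1/C2 relation and unveil the isopropenyl group, while the chiral ligand selects the aldehyde face so that C2 is R and C1 is R.

Step 7
Reactants: 10 propargylic alcohol
Product: 11 C2 triethylsilyl ether of 10 (C18 acetate retained)
Conditions: TESCl, imidazole, CH2Cl2, 0 °C
Reagents that add atoms: chlorotriethylsilane, CC[Si](Cl)(CC)CC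
Why: Standard silylation of the secondary propargylic alcohol; a silyl ether at C2 cannot direct the later hydrostannation.

Step 8
Reactants: 11 C2 silyl ether acetate
Product: 12 (4R,5R,8E)-10-[(4-methoxybenzyl)oxy]-8-methyl-5-(prop-1-en-2-yl)-4-[(triethylsilyl)oxy]dec-8-en-2-yn-1-ol (free OH at C18)
Conditions: K2CO3 (0.2 equiv), MeOH, 0 °C
Reagents that add atoms: none
Why: Carbonate-catalysed transesterification removes the primary acetate, while the secondary TES ether and the PMB ether should be stable at 0 °C.

Step 9
Reactants: 12 C18 propargylic alcohol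
Product: 13 (2Z,4R,5R,8E)-10-[(4-methoxybenzyl)oxy]-8-methyl-5-(prop-1-en-2-yl)-2-(tributylstannyl)-4-[(triethylsilyl)oxy]deca-2,8-dien-1-ol (tin on C4, cis to C2)
Conditions: Bu3SnH, [Cp*RuCl]4 (cat.), CH2Cl2, rt
Reagents that add atoms: tributyltin hydride, CCCC[SnH](CCCC)CCCC
Why: Ruthenium-catalysed trans-hydrostannation: the free C18 hydroxyl hydrogen-bonds to the chloride ligand and steers tin to the proximal alkyne carbon C4, and anti addition places tin cis to C2, the geometry needed for C2 and C5 to be cis.

Step 10
Reactants: 13 alkenylstannane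
Product: 14 (2Z,4R,5R,8E)-2-iodo-10-[(4-methoxybenzyl)oxy]-8-methyl-5-(prop-1-en-2-yl)-4-[(triethylsilyl)oxy]deca-2,8-dien-1-ol
Conditions: I2 (1.05 equiv), CH2Cl2, −78 to 0 °C; aq. Na2S2O3
Reagents that add atoms: iodine, II
Why: Iododestannylation is an ipso substitution with retention of alkene geometry and should be much faster than any reaction of iodine with the other alkenes.

Step 11
Reactants: 14 iodo alcohol
Product: 15 C18 triethylsilyl ether of 14 (C4 alkenyl iodide, TES ethers at C2 and C18)
Conditions: TESCl, imidazole, CH2Cl2, 0 °C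
Reagents that add atoms: chlorotriethylsilane, CC[Si](Cl)(CC)CC
Why: Silylation of the primary allylic alcohol gives the same protecting group at C2 and C18 so both can be removed together at the end.

Step 12
Reactants: 16 (R)-3-hydroxydihydrofuran-2(3H)-one [(R)-α-hydroxy-γ-butyrolactone]
Product: 17 ethyl (R)-4-bromo-2-hydroxybutanoate (C5–C8 unit)
Conditions: HBr (gas), EtOH, 0 °C to rt
Reagents that add atoms: hydrogen bromide, Br; ethanol, CCO
Why: Acid-mediated lactone opening by bromide at the O-alkyl carbon C5 combined with Fischer esterification; the C7 stereocentre is not involved.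

Step 13
Reactants: 17 bromo hydroxy ester
Product: 18 ethyl (R)-4-bromo-2-[(tert-butyldimethylsilyl)oxy]butanoate
Conditions: TBSOTf, 2,6-lutidine, CH2Cl2, −78 to 0 °C
Reagents that add atoms: tert-butyldimethylsilyl triflate, CC(C)(C)[Si](C)(C)OS(=O)(=O)C(F)(F)F
Why: Silylation with a silyl triflate and a hindered base is fast at low temperature and avoids alkylation of a nucleophilic base by the primary bromide.

Step 14
Reactants: 18 bromo ester; 15 alkenyl iodide
Product: 20 seco ethyl ester [cembrane (1R,2S,7R), 3E, 11E; CO2Et at C8, OTBS at C7, OTES at C2 and C18, OPMB at C10], via alkylzinc bromide 19 (not isolated)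
Conditions: 18, Zn dust (activated with BrCH2CH2Br and TMSCl), LiCl, THF, 50 °C; then 15, Pd(OAc)2 (5 mol%), SPhos (10 mol%), THF, rt to 40 °C
Reagents that add atoms: none
Why: Negishi sp3–sp2 coupling: LiCl-assisted zinc insertion into the primary bromide tolerates the ester and silyl ether, and the alkylzinc should couple with the alkenyl iodide with retention of geometry to form C4–C5.

Step 15
Reactants: 20 seco ethyl ester; 21 tert-butyl acetate
Product: 23 seco tert-butyl β-keto ester (C8 ketone, C9 methylene, CO2t-Bu; C10 OPMB), via lithium enolate 22 (not isolated)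
Conditions: 21, LiN(i-Pr)2, THF, −78 °C; then 20, −78 to −40 °C; aq. NH4Cl
Reagents that add atoms: none
Why: Crossed Claisen condensation: the enolate adds to the α-silyloxy ethyl ester, and the β-keto ester formed is deprotonated at once at C9, which prevents a second addition and keeps C7 from enolising.

Step 16
Reactants: 23 seco β-keto ester
Product: 24 hydroxy β-keto ester (free OH at C10)
Conditions: DDQ, CH2Cl2/pH 7 buffer, 0 °C
Reagents that add atoms: none
Why: Oxidative PMB cleavage (hydride abstraction at the electron-rich benzylic carbon, then hydrolysis) is neutral and should spare the silyl ethers, the alkenes and the β-keto ester.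

Step 17
Reactants: 24 hydroxy β-keto ester
Product: 26 16-membered allyl β-keto lactone [(1R,2S,7R); ester O on C10, C8 ketone, OTES at C2 and C18, OTBS at C7], via acylketene 25 (not isolated)
Conditions: toluene, reflux, slow addition (final 1 mM), t-BuOH swept out with N2
Reagents that add atoms: none
Why: Thermal loss of tert-butanol from the β-keto ester gives an acylketene that is trapped by the C10 allylic alcohol (acylketene macrolactonisation); closure at oxygen is favoured at high dilution and needs no base, so C7 is not at risk.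

Step 18
Reactants: 26 16-membered allyl β-keto lactone
Product: 27 14-membered C8 ketone [(1R,2S,7R), 3E, 11E; OTES at C2 and C18, OTBS at C7]
Conditions: Pd(PPh3)4 (10 mol%), THF (5 mM), rt
Reagents that add atoms: none
Why: Oxidative addition of zerovalent palladium to the allylic C10–O bond gives a π-allylpalladium cation (C10–C11–C12) paired with the β-keto carboxylate; loss of CO2 then generates the enolate at C9 only, which attacks the allyl unit and releases the catalyst. The closest known reaction is the palladium-catalysed Carroll-type decarboxylative allylation of allyl β-keto esters, run here inside a macrolactone so that it becomes a two-atom ring contraction. The 14-membered ring closes by attack of C9 on the distal primary terminus C10 of the tethered allyl unit, so that all three allyl carbons lie in the ring; attack at the proximal tertiary terminus C12 would give a strained 12-membered ring with a quaternary carbon and is disfavoured. No stereocentre is created, and C7 should be safe because enolate and electrophile arise together under neutral conditions and the enolate forms only on the C9 side. The step needs C10 regioselectivity and retention of the E geometry at C11=C12; the allyl unit can only isomerise through an unfavourable tertiary σ-complex at C12, and ion-pair collapse at C10 is expected to be faster. High dilution suppresses intermolecular allylation, and the allylic silyl ethers at C2 and C18 are not ionised by palladium.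

Step 19
Reactants: 27 C8 ketone
Product: 28 C8 exocyclic methylene compound (C19 installed; silyl ethers unchanged)
Conditions: Cp2TiMe2, toluene/THF, 70 °C, dark
Reagents that add atoms: dimethyltitanocene, C[Ti](C)(C1C=CC=C1)C1C=CC=C1
Why: Petasis methylenation: the titanium methylidene formed on heating undergoes [2+2] addition and cycloreversion with the ketone and is non-basic, so C7 should not epimerise.

Step 20
Reactants: 28 tris-silyl ether
Product: 29 C2,C18-diol (OTBS at C7 retained)
Conditions: PPTS (cat.), MeOH/CH2Cl2, 0 °C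
Reagents that add atoms: none
Why: Mild acid-catalysed methanolysis should cleave the two TES ethers and leave the bulkier secondary TBS ether.

Step 21
Reactants: 29 diol
Product: 30 C2,C18-diacetate (OTBS at C7)
Conditions: Ac2O, pyridine, DMAP (cat.), CH2Cl2, 0 °C to rt
Reagents that add atoms: acetic anhydride, CC(=O)OC(C)=O
Why: DMAP-catalysed acylation of the primary and the secondary allylic alcohol; no other free hydroxyl is present.

Step 22
Reactants: 30 diacetate silyl ether
Product: 31 target, (1R,2S,7R,3E,11E)-2,18-diacetoxycembra-3,8(19),11,15-tetraen-7-ol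
Conditions: HF·pyridine, pyridine, THF, 0 °C to rt
Reagents that add atoms: none
Why: Buffered fluoride desilylation removes the C7 TBS group without basic conditions, so the acetates should neither hydrolyse nor migrate.

**Compound list**

1 | geraniol | CC(C)=CCC/C(C)=C/CO | starting material
2 | sodium geranoxide (formed in situ) | CC(C)=CCC/C(C)=C/C[O-].[Na+] | intermediate
3 | geranyl 4-methoxybenzyl ether | COc1ccc(COC/C=C(\C)CCC=C(C)C)cc1 | intermediate
4 | (2E,6E)-8-[(4-methoxybenzyl)oxy]-2,6-dimethylocta-2,6-dien-1-ol | COc1ccc(COC/C=C(\C)CC/C=C(\C)CO)cc1 | intermediate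
5 | (2E,6E)-8-bromo-1-[(4-methoxybenzyl)oxy]-3,7-dimethylocta-2,6-diene | COc1ccc(COC/C=C(\C)CC/C=C(\C)CBr)cc1 | intermediate
6 | 2-butyne-1,4-diol | OCC#CCO | starting material
7 | 4-hydroxybut-2-yn-1-yl acetate | CC(=O)OCC#CCO | intermediate
8 | 4-oxobut-2-yn-1-yl acetate | CC(=O)OCC#CC=O | intermediate
9 | C2 trimethylsilyl ether of 10 (formed in situ) | COc1ccc(COC/C=C(\C)CC[C@H](C(=C)C)[C@@H](O[Si](C)(C)C)C#CCOC(C)=O)cc1 | intermediate
10 | (4R,5R,8E)-4-hydroxy-10-[(4-methoxybenzyl)oxy]-8-methyl-5-(prop-1-en-2-yl)dec-8-en-2-yn-1-yl acetate | COc1ccc(COC/C=C(\C)CC[C@H](C(=C)C)[C@@H](O)C#CCOC(C)=O)cc1 | intermediate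
11 | (4R,5R,8E)-10-[(4-methoxybenzyl)oxy]-8-methyl-5-(prop-1-en-2-yl)-4-[(triethylsilyl)oxy]dec-8-en-2-yn-1-yl acetate | COc1ccc(COC/C=C(\C)CC[C@H](C(=C)C)[C@@H](O[Si](CC)(CC)CC)C#CCOC(C)=O)cc1 | intermediate
12 | (4R,5R,8E)-10-[(4-methoxybenzyl)oxy]-8-methyl-5-(prop-1-en-2-yl)-4-[(triethylsilyl)oxy]dec-8-en-2-yn-1-ol | COc1ccc(COC/C=C(\C)CC[C@H](C(=C)C)[C@@H](O[Si](CC)(CC)CC)C#CCO)cc1 | intermediate
13 | (2Z,4R,5R,8E)-10-[(4-methoxybenzyl)oxy]-8-methyl-5-(prop-1-en-2-yl)-2-(tributylstannyl)-4-[(triethylsilyl)oxy]deca-2,8-dien-1-ol | COc1ccc(COC/C=C(\C)CC[C@H](C(=C)C)[C@@H](O[Si](CC)(CC)CC)/C=C(/CO)[Sn](CCCC)(CCCC)CCCC)cc1 | intermediate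
14 | (2Z,4R,5R,8E)-2-iodo-10-[(4-methoxybenzyl)oxy]-8-methyl-5-(prop-1-en-2-yl)-4-[(triethylsilyl)oxy]deca-2,8-dien-1-ol | COc1ccc(COC/C=C(\C)CC[C@H](C(=C)C)[C@@H](O[Si](CC)(CC)CC)/C=C(/CO)I)cc1 | intermediate
15 | triethylsilyl ether of 14 (C4 iodide, OTES at C2 and C18, OPMB at C10) | COc1ccc(COC/C=C(\C)CC[C@H](C(=C)C)[C@@H](O[Si](CC)(CC)CC)/C=C(/CO[Si](CC)(CC)CC)I)cc1 | intermediate
16 | (R)-3-hydroxydihydrofuran-2(3H)-one | O=C1OCC[C@H]1O | starting material
17 | ethyl (R)-4-bromo-2-hydroxybutanoate | BrCC[C@H](C(=O)OCC)O | intermediate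
18 | ethyl (R)-4-bromo-2-[(tert-butyldimethylsilyl)oxy]butanoate | BrCC[C@H](C(=O)OCC)O[Si](C)(C)C(C)(C)C | intermediate
19 | [(R)-3-[(tert-butyldimethylsilyl)oxy]-4-ethoxy-4-oxobutyl]zinc bromide (formed in situ) | Br[Zn]CC[C@H](C(=O)OCC)O[Si](C)(C)C(C)(C)C | intermediate
20 | seco ethyl ester, (1R,2S,7R,3E,11E): CO2Et at C8, OTBS at C7, OTES at C2 and C18, OPMB at C10 | COc1ccc(COC/C=C(\C)CC[C@H](C(=C)C)[C@@H](O[Si](CC)(CC)CC)/C=C(/CO[Si](CC)(CC)CC)CC[C@H](C(=O)OCC)O[Si](C)(C)C(C)(C)C)cc1 | intermediate
21 | tert-butyl acetate | CC(=O)OC(C)(C)C | starting material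
22 | lithium enolate of tert-butyl acetate (formed in situ) | [Li+].C=C([O-])OC(C)(C)C | intermediate
23 | seco tert-butyl β-keto ester, (1R,2S,7R,3E,11E): C8 ketone, C9 methylene, CO2t-Bu, OPMB at C10 | COc1ccc(COC/C=C(\C)CC[C@H](C(=C)C)[C@@H](O[Si](CC)(CC)CC)/C=C(/CO[Si](CC)(CC)CC)CC[C@H](C(=O)CC(=O)OC(C)(C)C)O[Si](C)(C)C(C)(C)C)cc1 | intermediate
24 | hydroxy β-keto ester (free OH at C10) | OC/C=C(\C)CC[C@H](C(=C)C)[C@@H](O[Si](CC)(CC)CC)/C=C(/CO[Si](CC)(CC)CC)CC[C@H](C(=O)CC(=O)OC(C)(C)C)O[Si](C)(C)C(C)(C)C | intermediate
25 | acylketene (formed in situ) | OC/C=C(\C)CC[C@H](C(=C)C)[C@@H](O[Si](CC)(CC)CC)/C=C(/CO[Si](CC)(CC)CC)CC[C@H](C(=O)C=C=O)O[Si](C)(C)C(C)(C)C | intermediate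
26 | 16-membered allyl β-keto lactone, (1R,2S,7R,3E,11E): ester O on C10, C8 ketone, OTES at C2 and C18, OTBS at C7 | O=C1CC(=O)OC/C=C(\C)CC[C@H](C(=C)C)[C@@H](O[Si](CC)(CC)CC)/C=C(/CO[Si](CC)(CC)CC)CC[C@H]1O[Si](C)(C)C(C)(C)C | intermediate
27 | 14-membered C8 ketone, (1R,2S,7R,3E,11E): OTES at C2 and C18, OTBS at C7 | O=C1CC/C=C(\C)CC[C@H](C(=C)C)[C@@H](O[Si](CC)(CC)CC)/C=C(/CO[Si](CC)(CC)CC)CC[C@H]1O[Si](C)(C)C(C)(C)C | intermediate
28 | C8 exocyclic methylene tris-silyl ether | C=C1CC/C=C(\C)CC[C@H](C(=C)C)[C@@H](O[Si](CC)(CC)CC)/C=C(/CO[Si](CC)(CC)CC)CC[C@H]1O[Si](C)(C)C(C)(C)C | intermediate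
29 | C2,C18-diol with OTBS at C7 | C=C1CC/C=C(\C)CC[C@H](C(=C)C)[C@@H](O)/C=C(/CO)CC[C@H]1O[Si](C)(C)C(C)(C)C | intermediate
30 | C2,C18-diacetate with OTBS at C7 | C=C1CC/C=C(\C)CC[C@H](C(=C)C)[C@@H](OC(C)=O)/C=C(/COC(C)=O)CC[C@H]1O[Si](C)(C)C(C)(C)C | intermediate
31 | (1R,2S,7R,3E,11E)-2,18-diacetoxycembra-3,8(19),11,15-tetraen-7-ol | C=C1CC/C=C(\C)CC[C@H](C(=C)C)[C@@H](OC(C)=O)/C=C(/COC(C)=O)CC[C@H]1O | target

**Totals and risk**

Total step count: 22. Longest linear sequence: 18 steps (from geraniol 1 through steps 1–3, 6–11 and 14–22 to 31).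

Steps most likely to fail:

1. Step 18. After ionisation the allyl unit may lose a proton to give a diene and the open-chain methyl ketone, recombine at C12, be captured by a second molecule, or lose its E geometry. Fallback: starting from 24, the C10 hydroxyl is converted with methyl chloroformate and pyridine (CH2Cl2, 0 °C) into the allylic methyl carbonate F1. Pd(PPh3)4 in THF at high dilution (40–65 °C) then ionises the carbonate; the methoxide released deprotonates the β-keto ester, and the stabilised C9 carbanion alkylates the primary terminus C10 in a Tsuji–Trost macrocyclisation to give the 14-membered α-(tert-butoxycarbonyl) ketone F2. The tert-butyl ester is cleaved with TMSOTf and 2,6-lutidine (CH2Cl2, 0 °C), and the β-keto acid decarboxylates on aqueous work-up with gentle warming, which rejoins the route at 27. This replaces the unstabilised enolate by a soft, persistent nucleophile and closes the ring directly from the open chain.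

2. Step 6. The chiral chromium complex may discriminate the aldehyde faces poorly, the slim alkynyl aldehyde may erode the anti preference, or the ynal may be consumed by reductive side reactions. Fallback: starting from 5, palladium-catalysed borylation with bis(pinacolato)diboron (Pd2(dba)3 cat., toluene, 50 °C) gives the linear (E)-allylboronate F3. F3 adds to 8 in the presence of a chiral BINOL-derived phosphoric acid (TRIP type, 5 mol%, toluene, −30 °C) through a closed six-membered transition state, in which the E-boronate gives the anti product and the acid sets the face; oxidative or aqueous work-up rejoins the route at 10. No low-valent metal is present, so reductive pathways are excluded.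

3. Step 17. Ketene formation from the tert-butyl ester may be slow relative to thermal decay, the ketene may be recaptured by tert-butanol, or oligomers may form. Fallback: starting from 20, Claisen condensation with the lithium enolate of S-tert-butyl thioacetate (THF, −78 to −40 °C) gives the PMB-protected β-keto thioester F4, and DDQ (CH2Cl2/pH 7 buffer, 0 °C) frees the C10 alcohol to give the hydroxy β-keto thioester F5. Slow addition of F5 to AgO2CCF3 and Na2HPO4 in THF at room temperature under high dilution activates the thioester through the thiophilic silver salt and closes the lactone, which rejoins the route at 26. The ring closure then runs at room temperature by electrophilic activation and not by thermolysis.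

**Further compounds**

F1 | step 18 | C10 methyl carbonate of hydroxy β-keto ester 24 | COC(=O)OC/C=C(\C)CC[C@H](C(=C)C)[C@@H](O[Si](CC)(CC)CC)/C=C(/CO[Si](CC)(CC)CC)CC[C@H](C(=O)CC(=O)OC(C)(C)C)O[Si](C)(C)C(C)(C)C
F2 | step 18 | 14-membered C8 ketone carrying CO2t-Bu at C9 (C9 epimers) | O=C1C(C(=O)OC(C)(C)C)C/C=C(\C)CC[C@H](C(=C)C)[C@@H](O[Si](CC)(CC)CC)/C=C(/CO[Si](CC)(CC)CC)CC[C@H]1O[Si](C)(C)C(C)(C)C
F3 | step 6 | (2E,6E)-allylboronic acid pinacol ester derived from 5 | COc1ccc(COC/C=C(\C)CC/C=C(\C)CB2OC(C)(C)C(C)(C)O2)cc1
F4 | step 17 | seco S-tert-butyl β-keto thioester with OPMB at C10 | COc1ccc(COC/C=C(\C)CC[C@H](C(=C)C)[C@@H](O[Si](CC)(CC)CC)/C=C(/CO[Si](CC)(CC)CC)CC[C@H](C(=O)CC(=O)SC(C)(C)C)O[Si](C)(C)C(C)(C)C)cc1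
F5 | step 17 | seco S-tert-butyl β-keto thioester with free OH at C10 | OC/C=C(\C)CC[C@H](C(=C)C)[C@@H](O[Si](CC)(CC)CC)/C=C(/CO[Si](CC)(CC)CC)CC[C@H](C(=O)CC(=O)SC(C)(C)C)O[Si](C)(C)C(C)(C)C
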